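Retrosynthesis: after removal of all O-alkyl groups, ring A of the apigenin half is opened at C6–C7 (retro-6π) and at C8–C8a (retro-Wolff). The inter-flavone bond C8–C8'' is then cut at the diazo carbon, and the remaining 4-pyranone is cut at its C3–vinyl bond and its Claisen bonds.
Enabling feature: in ring A of the apigenin half, C7 (OH) lies between C6–H and C8, and C8 carries the luteolin aryl group and is bonded to C8a of ring C. C5 (O) is bonded to C4a. This is the substitution pattern produced when a ketene C7=C8 closes across the C8a=C4a bond onto a 1-alkoxyvinyl unit C5=C6.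
Forward: rings B and C of apigenin are made first (Claisen condensation and cyclodehydration). Pyranone C3 receives an ethoxyvinyl group, the C2 ester becomes a diazoketone, and the finished luteolin half (bought as its tetramethyl ether) is attached at the diazo carbon. Ring A closes last, followed by global dealkylation.
Stereochemistry: the target has no stereocentre, and the 8,8'' axis appears only when ring A aromatises.

Key step: step 8

Assumption: the structure defines no configuration at the hindered 8,8'' axis, so the biaryl is made and delivered as the racemate.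
Locants: plain and single-primed numbers refer to the apigenin half, doubly and triply primed numbers to the luteolin half.

Step 1
Reactants: 1 1-(4-methoxyphenyl)butane-1,3-dione; 2 diethyl oxalate
Product: 4 ethyl 6-(4-methoxyphenyl)-4-oxo-4H-pyran-2-carboxylate, via trioxohexanoate 3 (not isolated)
Conditions: NaOEt (2.2 equiv), EtOH, 0 °C to rt; then conc. HCl, EtOH, reflux
Reagents that add atoms: none
Why: A Claisen condensation at the terminal methyl group of the diketone (non-enolisable oxalate as acceptor, excess alkoxide driving the equilibrium through the polyenolate) gives the 1,3,5-tricarbonyl array of 3, and acid then closes it by the classical cyclodehydration of such arrays, the enol oxygen on the aryl side adding to the keto-ester carbonyl, which is the standard entry to 6-aryl-4-pyranone-2-carboxylates.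

Step 2
Reactants: 4 ethyl 6-(4-methoxyphenyl)-4-oxo-4H-pyran-2-carboxylate
Product: 6 ethyl 3-iodo-6-(4-methoxyphenyl)-4-oxo-4H-pyran-2-carboxylate, via pyranon-3-ylzinc chloride 5 (not isolated)
Conditions: TMPZnCl·LiCl (1.2 equiv), THF, 25 °C; then I2, THF, 0 °C
Reagents that add atoms: iodine [I][I]; TMPZnCl·LiCl CC1(C)CCCC(C)(C)N1[Zn]Cl.[Li+].[Cl-] (zinc and chlorine in 5 only)
Why: Directed zincation by a hindered TMP-zinc amide, a reaction type established at C3 of chromones, should take the C3–H because only this hydrogen lies between two coordinating carbonyl groups (C4=O, C2 ester) and feels the inductive pull of the ester, the covalent C–Zn bond leaves ester and pyranone untouched, and iodolysis then fixes the position.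

Step 3
Reactants: 6 ethyl 3-iodo-6-(4-methoxyphenyl)-4-oxo-4H-pyran-2-carboxylate
Product: 7 ethyl 3-(1-ethoxyvinyl)-6-(4-methoxyphenyl)-4-oxo-4H-pyran-2-carboxylate
Conditions: tributyl(1-ethoxyvinyl)stannane (1.3 equiv), Pd(PPh3)4 (5 mol %), CuI (10 mol %), DMF, 80 °C; Et3N-buffered work-up and silica
Reagents that add atoms: tributyl(1-ethoxyvinyl)stannane CCCC[Sn](CCCC)(CCCC)C(=C)OCC
Why: The Stille coupling of α-iodoenone-type C(sp2)–I bonds (3-iodochromones, 3-iodoflavones) tolerates esters, tributyl(1-ethoxyvinyl)stannane is the usual carrier of this two-carbon enol ether unit, CuI helps transmetalation at the flanked carbon, and a base-buffered work-up keeps the enol ether that will supply C5 and C6 of ring A.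

Step 4
Reactants: 7 ethyl 3-(1-ethoxyvinyl)-6-(4-methoxyphenyl)-4-oxo-4H-pyran-2-carboxylate
Product: 8 potassium 3-(1-ethoxyvinyl)-6-(4-methoxyphenyl)-4-oxo-4H-pyran-2-carboxylate
Conditions: KOSiMe3 (1.05 equiv), THF, 0 °C to rt; salt collected by filtration and dried
Reagents that add atoms: potassium trimethylsilanolate C[Si](C)(C)[O-].[K+]
Why: Anhydrous ester cleavage by trimethylsilanolate (acyl substitution followed by silyl transfer to ethoxide) delivers the carboxylate salt directly, so the pyranone never meets aqueous hydroxide and the enol ether never meets a neighbouring free carboxylic acid that could protonate it and lactonise.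

Step 5
Reactants: 8 potassium 3-(1-ethoxyvinyl)-6-(4-methoxyphenyl)-4-oxo-4H-pyran-2-carboxylate
Product: 10 2-(diazoacetyl)-3-(1-ethoxyvinyl)-6-(4-methoxyphenyl)-4H-pyran-4-one, via mixed anhydride 9 (not isolated)
Conditions: i-BuOCOCl (1.05 equiv), THF, −15 °C; then CH2N2 (3 equiv), Et2O, −15 to 0 °C, dark
Reagents that add atoms: diazomethane C=[N+]=[N-]; isobutyl chloroformate CC(C)COC(=O)Cl (atoms in 9 only)
Why: This is the diazoketone-forming half of the Arndt–Eistert sequence run through a mixed carbonic anhydride, in which the small nucleophile diazomethane attacks the more electrophilic pyranone-2-carbonyl group and the departing alkyl carbonate takes up the proton, so no mineral acid arises that could harm the enol ether or the diazo group.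

Step 6
Reactants: 11 5,7,3',4'-tetramethoxyflavone
Product: 12 8-iodo-5,7,3',4'-tetramethoxyflavone
Conditions: I2 (1.05 equiv), CF3CO2Ag (1.05 equiv), CHCl3, 0 °C to rt, dark
Reagents that add atoms: iodine [I][I]
Why: Electrophilic aromatic iodination with silver-activated iodine goes to the phloroglucinol-type ring A as the most electron-rich ring, and in flavones whose 5-oxygen is alkylated it goes to C8 in preference to C6, which is the established way to the 8-iodoflavones used as coupling partners.

Step 7
Reactants: 10 2-(diazoacetyl)-3-(1-ethoxyvinyl)-6-(4-methoxyphenyl)-4H-pyran-4-one; 12 8-iodo-5,7,3',4'-tetramethoxyflavone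
Product: 13 2-[diazo(5,7,3',4'-tetramethoxyflavon-8-yl)acetyl]-3-(1-ethoxyvinyl)-6-(4-methoxyphenyl)-4H-pyran-4-one
Conditions: Pd(PPh3)4 (5–10 mol %), Ag2CO3 (0.5 equiv), Et3N (1.3 equiv), toluene, rt, dark
Reagents that add atoms: none
Why: The palladium-catalysed C–H arylation of acyldiazomethanes by aryl iodides is a known room-temperature cross-coupling (oxidative addition of zerovalent palladium to the C8–I bond of 12, silver-assisted replacement of iodide by the deprotonated diazo carbon, reductive elimination with the diazo group kept), and 8-iodoflavones are proven partners in palladium couplings in spite of their two ortho oxygen substituents.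

Step 8
Reactants: 13 2-[diazo(5,7,3',4'-tetramethoxyflavon-8-yl)acetyl]-3-(1-ethoxyvinyl)-6-(4-methoxyphenyl)-4H-pyran-4-one
Product: 16 5-ethoxy-7-hydroxy-4'-methoxy-8-(5,7,3',4'-tetramethoxyflavon-8-yl)flavone, via ketene 14 (not isolated), via cyclohexadienone 15 (not isolated)
Conditions: hν (450 nm LEDs), dry degassed toluene (0.005 M), 15 °C; then dark, 80 °C
Reagents that add atoms: none
Why: Proposed new method: excitation of the weak visible band of the diazoketone, at a wavelength where neither the flavone nor the pyranone absorbs, expels N2 and the pyranon-2-yl group moves from the acyl carbon to the diazo carbon (Wolff rearrangement, new C8–C8a bond), so that in ketene 14 the old carbonyl carbon is C7 and the aryl-bearing carbon is C8. The ketene C7=C8 bond, the C8a=C4a bond of ring C and the ethoxyvinyl C5=C6 bond sit on adjacent ring carbons in an enforced cis relation, and ring A closes by a thermal disrotatory 6π electrocyclisation (new C6–C7 bond) that is polarity-matched because the nucleophilic CH2 terminus of the enol ether meets the electrophilic ketene carbon; dienone 15 then enolises irreversibly to the C7 phenol. The closest known reaction types are the photochemical Wolff rearrangement of 2-diazo-1,2-diarylethanones to diarylketenes and the dienylketene-to-phenol closure that ends the diazoketone variant of the Danheiser annulation; what has not been shown is a 4-pyranon-2-yl migrating group combined with direct closure of the ketene onto a ring-bound alkoxyvinyl group. No stereocentre is formed, and the C8–C8'' bond, made in step 7 at an open-chain sp2 carbon, turns into a hindered (racemic) biaryl axis only when ring A aromatises. The step needs the 1,2-shift to outrun capture of the ketocarbene (cyclopropanation of the enol ether, insertion into the C7''-OMe group, ylide formation at a carbonyl oxygen) and needs ring closure to outrun hydration or dimerisation of the ketene. The first is served by the good migratory aptitude of sp2 groups in photochemical Wolff reactions of aryl diazoketones and by cool irradiation, the second by high dilution in a dry non-nucleophilic solvent, by the two bulky ketene substituents and by the intramolecular six-centre geometry.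

Step 9
Reactants: 16 5-ethoxy-7-hydroxy-4'-methoxy-8-(5,7,3',4'-tetramethoxyflavon-8-yl)flavone
Product: 17 8-(5,7,3',4'-tetrahydroxyflavon-8-yl)-5,7,4'-trihydroxyflavone (apigenin and luteolin joined C8 to C8'', CNP0408047.0)
Conditions: BBr3 (15 equiv), CH2Cl2, −78 °C to 40 °C; then MeOH, H2O
Reagents that add atoms: none
Why: Exhaustive aryl ether cleavage with BBr3 (Lewis acid-assisted SN2 dealkylation) is the standard last step for biflavone alkyl ethers, the peri 5-OEt and 5''-OMe groups going first through chelation to the C4 carbonyl groups, and it avoids the hot protic acid that triggers Wessely–Moser isomerisation of 8-substituted 5,7-dihydroxyflavones.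

Compound list
1 | 1-(4-methoxyphenyl)butane-1,3-dione | COc1ccc(cc1)C(=O)CC(C)=O | starting material
2 | diethyl oxalate | CCOC(=O)C(=O)OCC | starting material
3 | ethyl 6-(4-methoxyphenyl)-2,4,6-trioxohexanoate (formed as its sodium enolate) | CCOC(=O)C(=O)CC(=O)CC(=O)c1ccc(OC)cc1 | intermediate
4 | ethyl 6-(4-methoxyphenyl)-4-oxo-4H-pyran-2-carboxylate | CCOC(=O)c1cc(=O)cc(-c2ccc(OC)cc2)o1 | intermediate
5 | [2-(ethoxycarbonyl)-6-(4-methoxyphenyl)-4-oxo-4H-pyran-3-yl]zinc chloride | CCOC(=O)c1oc(-c2ccc(OC)cc2)cc(=O)c1[Zn]Cl | intermediate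
6 | ethyl 3-iodo-6-(4-methoxyphenyl)-4-oxo-4H-pyran-2-carboxylate | CCOC(=O)c1oc(-c2ccc(OC)cc2)cc(=O)c1I | intermediate
7 | ethyl 3-(1-ethoxyvinyl)-6-(4-methoxyphenyl)-4-oxo-4H-pyran-2-carboxylate | CCOC(=O)c1oc(-c2ccc(OC)cc2)cc(=O)c1C(=C)OCC | intermediate
8 | potassium 3-(1-ethoxyvinyl)-6-(4-methoxyphenyl)-4-oxo-4H-pyran-2-carboxylate | [K+].[O-]C(=O)c1oc(-c2ccc(OC)cc2)cc(=O)c1C(=C)OCC | intermediate
9 | 3-(1-ethoxyvinyl)-6-(4-methoxyphenyl)-4-oxo-4H-pyran-2-carboxylic isobutyl carbonic anhydride | CC(C)COC(=O)OC(=O)c1oc(-c2ccc(OC)cc2)cc(=O)c1C(=C)OCC | intermediate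
10 | 2-(diazoacetyl)-3-(1-ethoxyvinyl)-6-(4-methoxyphenyl)-4H-pyran-4-one | [N-]=[N+]=CC(=O)c1oc(-c2ccc(OC)cc2)cc(=O)c1C(=C)OCC | intermediate
11 | 5,7,3',4'-tetramethoxyflavone | COc1ccc(cc1OC)-c1cc(=O)c2c(OC)cc(OC)cc2o1 | starting material
12 | 8-iodo-5,7,3',4'-tetramethoxyflavone | Ic1c(OC)cc(OC)c2c(=O)cc(-c3ccc(OC)c(OC)c3)oc12 | intermediate
13 | 2-[diazo(5,7,3',4'-tetramethoxyflavon-8-yl)acetyl]-3-(1-ethoxyvinyl)-6-(4-methoxyphenyl)-4H-pyran-4-one | C=C(OCC)c1c(C(=O)C(=[N+]=[N-])c2c(OC)cc(OC)c3c(=O)cc(-c4ccc(OC)c(OC)c4)oc23)oc(-c2ccc(OC)cc2)cc1=O | intermediate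
14 | [3-(1-ethoxyvinyl)-6-(4-methoxyphenyl)-4-oxo-4H-pyran-2-yl](5,7,3',4'-tetramethoxyflavon-8-yl)ketene | C=C(OCC)c1c(C(=C=O)c2c(OC)cc(OC)c3c(=O)cc(-c4ccc(OC)c(OC)c4)oc23)oc(-c2ccc(OC)cc2)cc1=O | intermediate
15 | 5-ethoxy-2-(4-methoxyphenyl)-8-(5,7,3',4'-tetramethoxyflavon-8-yl)-6H-chromene-4,7-dione | CCOC1=C2C(=O)C=C(c3ccc(OC)cc3)OC2=C(c2c(OC)cc(OC)c3c(=O)cc(-c4ccc(OC)c(OC)c4)oc23)C(=O)C1 | intermediate
16 | 5-ethoxy-7-hydroxy-4'-methoxy-8-(5,7,3',4'-tetramethoxyflavon-8-yl)flavone (racemic axis) | CCOc1cc(O)c(-c2c(OC)cc(OC)c3c(=O)cc(-c4ccc(OC)c(OC)c4)oc23)c2oc(-c3ccc(OC)cc3)cc(=O)c12 | intermediate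
17 | 8-(5,7,3',4'-tetrahydroxyflavon-8-yl)-5,7,4'-trihydroxyflavone (racemic axis) | O=c1cc(-c2ccc(O)cc2)oc2c(-c3c(O)cc(O)c4c(=O)cc(-c5ccc(O)c(O)c5)oc34)c(O)cc(O)c12 | target

Total step count: 9. Longest linear sequence: 8 steps (steps 1 to 5, then 7, 8 and 9).

Steps most likely to fail

Step 8. The ketocarbene may be intercepted before the 1,2-shift, by cyclopropanation of the enol ether or by C–H insertion into the neighbouring methoxy group. The crowded ketene may also be consumed by traces of water before it reaches the geometry needed for ring closure. The fallback uses known chemistry and forms the 8,8'' bond between two finished flavones. It sets out from 12.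
- Commercial 5,7,4'-trimethoxyflavone is iodinated under the conditions of step 6 to 8-iodo-5,7,4'-trimethoxyflavone F1.
- Miyaura borylation (B2pin2, PdCl2(dppf), KOAc, dioxane, 90 °C) should convert this into 5,7,4'-trimethoxyflavon-8-ylboronic acid pinacol ester F2.
- Suzuki–Miyaura coupling of this boronate with 12 (Pd(OAc)2, SPhos, K3PO4, toluene/H2O, 100 °C) uses a ligand system made for tetra-ortho-substituted biaryls and should give the 8,8''-biflavone heptamethyl ether F3.
- BBr3 as in step 9 brings the sequence back to the route at 17.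

Step 7. Oxidative addition and C–C reductive elimination may be slow at a carbon flanked by two oxygen substituents. During that time, silver- or palladium-induced loss of N2 from 10 can take over. The fallback reverses the order of bond formation, so that the diazo carbon is first placed on the flavone and then acylated. It sets out from 12 and takes the acyl partner 9 from step 5.
- Reductive carbonylation of 12 (CO, HCO2Na, PdCl2(PPh3)2, DMF, 100 °C) should give 8-formyl-5,7,3',4'-tetramethoxyflavone F4.
- Condensation with TsNHNH2 in MeOH gives the (E)-tosylhydrazone of the 8-formylflavone F5.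
- Bamford–Stevens elimination of its sodium salt (NaOMe, then BnEt3NCl, toluene, 40 °C) gives 8-(diazomethyl)-5,7,3',4'-tetramethoxyflavone F6.
- This aryldiazomethane is added to 9 in place of diazomethane (THF, −15 °C to rt). Acylation at the diazo carbon, with the alkyl carbonate taking up the proton, comes back to the route at 13.

Step 2. Metalation at C5 may compete with metalation at C3, or the metalated pyranone may open by β-elimination of the ring oxygen. The fallback places a leaving group at C3 through the choice of building block, so no site selection is needed. It sets out from 2.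
- 4'-Methoxyacetophenone and ethyl (benzyloxy)acetate undergo a crossed Claisen condensation (NaH, THF) to 4-(benzyloxy)-1-(4-methoxyphenyl)butane-1,3-dione F7.
- Its dianion (LiN(SiMe3)2, 2.2 equiv, THF, −78 °C) is acylated by 2 at the benzyloxy-bearing carbon to give ethyl 3-(benzyloxy)-6-(4-methoxyphenyl)-2,4,6-trioxohexanoate F8.
- Acid (TsOH, toluene, 60 °C) closes this to ethyl 3-(benzyloxy)-6-(4-methoxyphenyl)-4-oxo-4H-pyran-2-carboxylate F9.
- Hydrogenolysis (H2, Pd/C, EtOAc) gives ethyl 3-hydroxy-6-(4-methoxyphenyl)-4-oxo-4H-pyran-2-carboxylate F10.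
- Tf2O and pyridine in CH2Cl2 give ethyl 6-(4-methoxyphenyl)-4-oxo-3-(trifluoromethylsulfonyloxy)-4H-pyran-2-carboxylate F11.
- A Stille coupling with tributyl(1-ethoxyvinyl)stannane (Pd(PPh3)4, LiCl, dioxane, 90 °C) comes back to the route at 7.

Further compounds
F1 | step 8 | 8-iodo-5,7,4'-trimethoxyflavone | Ic1c(OC)cc(OC)c2c(=O)cc(-c3ccc(OC)cc3)oc12
F2 | step 8 | 5,7,4'-trimethoxyflavon-8-ylboronic acid pinacol ester | COc1ccc(cc1)-c1cc(=O)c2c(OC)cc(OC)c(B3OC(C)(C)C(C)(C)O3)c2o1
F3 | step 8 | 8,8''-biflavone heptamethyl ether (5,7,4'-trimethoxyflavone joined at C8 to C8 of 5,7,3',4'-tetramethoxyflavone) | COc1ccc(cc1)-c1cc(=O)c2c(OC)cc(OC)c(c2o1)-c1c(OC)cc(OC)c2c(=O)cc(oc12)-c1ccc(OC)c(OC)c1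
F4 | step 7 | 8-formyl-5,7,3',4'-tetramethoxyflavone | COc1ccc(cc1OC)-c1cc(=O)c2c(OC)cc(OC)c(C=O)c2o1
F5 | step 7 | (E)-tosylhydrazone of the 8-formylflavone | COc1ccc(cc1OC)-c1cc(=O)c2c(OC)cc(OC)c(/C=N/NS(=O)(=O)c3ccc(C)cc3)c2o1
F6 | step 7 | 8-(diazomethyl)-5,7,3',4'-tetramethoxyflavone | COc1ccc(cc1OC)-c1cc(=O)c2c(OC)cc(OC)c(C=[N+]=[N-])c2o1
F7 | step 2 | 4-(benzyloxy)-1-(4-methoxyphenyl)butane-1,3-dione | COc1ccc(cc1)C(=O)CC(=O)COCc1ccccc1
F8 | step 2 | ethyl 3-(benzyloxy)-6-(4-methoxyphenyl)-2,4,6-trioxohexanoate | CCOC(=O)C(=O)C(OCc1ccccc1)C(=O)CC(=O)c1ccc(OC)cc1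
F9 | step 2 | ethyl 3-(benzyloxy)-6-(4-methoxyphenyl)-4-oxo-4H-pyran-2-carboxylate | CCOC(=O)c1oc(-c2ccc(OC)cc2)cc(=O)c1OCc1ccccc1
F10 | step 2 | ethyl 3-hydroxy-6-(4-methoxyphenyl)-4-oxo-4H-pyran-2-carboxylate | CCOC(=O)c1oc(-c2ccc(OC)cc2)cc(=O)c1O
F11 | step 2 | ethyl 6-(4-methoxyphenyl)-4-oxo-3-(trifluoromethylsulfonyloxy)-4H-pyran-2-carboxylate | CCOC(=O)c1oc(-c2ccc(OC)cc2)cc(=O)c1OS(=O)(=O)C(F)(F)F
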